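**Analysis of the target**

The target is a tricyclic meroterpenoid. Ring A is a 2-acylcyclohexane-1,3,5-trione drawn as its enol (C1 carbonyl, C2 acylated carbon, C3 enol carbon, C4 methyl/prenyl carbon, C5 carbonyl, C6); C6 is a spiro carbon shared with ring B, a cyclohexane that is cis-fused to the cyclopentane ring C. There are seven stereocentres: the (R)-carbon of the 2-methylbutanoyl chain, the (S)-configured quaternary C4 of ring A, the spiro carbon, the two ring-fusion methines, and two tertiary methyl carbinols, one in ring B and one in ring C, each next to a different fusion carbon. In the hydrindane both fusion hydrogens and both carbinol methyl groups lie on one face and both hydroxyls on the other, so each hydroxyl sits on the concave side, cis to the neighbouring ring; at the spiro carbon the C5 carbonyl is cis to the ring B hydroxyl. C4 of ring A and the side-chain centre are insulated from the hydrindane by carbonyl groups, so each needs its own source of chirality. Sensitive features are the acidic, chelating β-triketone (retro-Claisen cleavage, O- versus C-reactivity), the prenyl group (acid-induced cyclisation onto the enol oxygen), two dehydration-prone tertiary alcohols and the epimerisable α-carbon of the acyl chain. The difficulty lies in the spiro quaternary carbon, which is flanked by two carbonyls with a second quaternary carbon two bonds away, and in placing every substituent of the hydrindane on its more hindered face. The plan rests on ring A being a cyclic triketide: C6 is the γ-carbon of the C1/C3 β-dicarbonyl unit, and the C5 carbonyl can be traced back to an ester carried by C4.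

**Retrosynthetic reasoning**

25 from 24: the last operation only frees the two tertiary alcohols. They stay silylated until then so that they cannot lactonise onto, or form hemiketals with, the ring A carbonyls during the base chemistry.

24 from 21 and 22: the C2–acyl bond is cut. A cyclic 1,3-dione is C-acylated reliably by O-acylation and O-to-C acyl transfer, the acid 22 brings its stereocentre ready-made, and doing this late keeps the epimerisable α-carbon away from strong base.

21 from 19 (key disconnection): the ring A bond between the spiro carbon C6 and the C5 carbonyl carbon is cut, giving the open-chain β-diketone ester 19. Cut here, the nucleophile is the γ-carbon of a β-diketone, which is reachable as a dianion terminus; the electrophile is an ester on a carbon without α-hydrogen, so the methyl/prenyl centre cannot epimerise; and the product is an acidic 1,3-dione whose deprotonation drives the closure. Cutting C6–C1 instead would require acylating a simple ester enolate and then closing a ring onto a hindered ester; cutting at C2 or C3 would not create the spiro centre. The forward reaction must acylate the ring B enolate carbon on the face cis to the ring B silyloxy group.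

19 from 12 and 17: the bond between the central CH2 and the carbonyl attached to ring B is cut (crossed Claisen). The methyl ketone 17 has a single enolisable position, so its enolate is unambiguous; the hydrindane enters as the simple ester 12, whose ester-bearing stereocentre need not be controlled because it is planarised in the key step.

17 from 13 with 14 (via 15): the prenyl–C bond at the quaternary centre is cut. An acyclic α-methyl acetoacetate is a poor substrate for catalytic enantioselective alkylation because its enolate geometry is not fixed, so the face is controlled through the chelated enamine 15 made with the recoverable amino ester 14.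

12 from 11, 10 and 9: only functional-group changes (loss of one ester group, silylation, saturation of the ring C alkene). The geminal diester of 9–11 is the handle that allowed both ring B bonds at that carbon to be made by malonate chemistry.

9 from 7: the ring B bond between the ring B carbinol carbon and its neighbouring fusion carbon is cut (carbonyl-ene). This one cut closes ring B, sets the cis ring fusion through the tether, and sets the ring B carbinol because the carbonyl oxygen must reach an allylic hydrogen on the same face of ring C.

7 from 6, and 6 from 4 and 2: the acetonyl–malonate bond is cut (enolate alkylation), then the bond between the ring C fusion carbon and the exocyclic CH2 (intermolecular ene reaction). The ene reaction places the malonate unit next to the carbinol and moves the double bond to exactly the position needed for the later ring B closure; the forward step must deliver the enophile to the oxygen-bearing face.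

4 from 3 and 2 from 1: ring-closing metathesis of 3 delivers the carbinol stereocentre of ring C from the chiral pool, and 1 is methylenated to the enophile 2.

**Alternatives that were turned down**

Alternative 1: The three ring-forming C–C bonds of the hydrindane are cut at once, back to (S)-linalool (3) and dimethyl malonate (1). In the forward step, one-electron oxidation of 1 by a metal carboxylate gives a malonyl radical that adds to the vinyl CH2 of 3. The resulting secondary radical closes ring C onto the trisubstituted alkene; the tertiary radical is oxidised to an isopropenyl group; and a second oxidation of the now mono-alkylated malonate closes ring B in the 6-endo mode, leaving the gem-diester A1 with an exocyclic methylene.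
- For: three bonds and both carbocycles in one operation from two commercial compounds, with all ten terpenoid carbons of 3 used. On step count it is clearly stronger than the chosen route, which needs six steps to reach the comparable diester 10.
- Against: the electrophilic malonyl radical should prefer the electron-rich trisubstituted alkene of 3 over the vinyl group. The tertiary allylic alcohol is exposed to hot acidic oxidising medium. The relative configuration of the two fusion carbons to the carbinol depends on a modest conformational bias of an acyclic radical. A1 still lacks the ring B carbinol, whose oxygen lies on the concave face where electrophilic oxygenation of the methylene would not deliver it.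
- Comparison: the chosen route gives up the one-pot economy but fixes every hydrindane centre by a tether or a concerted transition state.

Alternative 2: The bond from C6 of ring A to its CH2 and the ring C bond between a cyclopentanone carbonyl carbon and the adjacent fusion carbon are cut together; ring B is closed afterwards by C-alkylation of the trione with an epoxide. In the forward step, irradiation of an enolised 2-acyl trione whose acyl chain ends in a vinyl group gives a [2+2] adduct (acyl carbon to inner vinyl carbon, ring A carbon to vinyl CH2), and retro-aldol opening of the cyclobutanol gives A2.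
- For: no protecting or activating groups; the acyl side chain and the methyl/prenyl centre are on board from the start, so no late acylation is needed; the later epoxide opening would create the spiro carbon and the ring B carbinol together. In convergence it is as strong as or stronger than the chosen route.
- Against: the photosubstrate has several enol chromophores and a prenyl alkene that can compete as the cycloaddition partner. The fusion carbon α to the cyclopentanone of A2 is epimerisable, and trans is favoured where the target needs cis. The epoxide (future ring B carbinol) has no controlling element. The spiro carbon would arise by alkylating a planar trione carbon whose faces differ only through the remote methyl/prenyl centre, with O-alkylation as a competitor.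
- Comparison: the chosen route has every hydrindane centre in place before ring A exists and sets the spiro centre under the control of a conformationally biased ring B.

Alternative 3: The ring B bond between the carbinol carbon and the fusion carbon is cut at the very end. In the forward step, an acetonyl ketone on the already quaternary spiro carbon adds as enophile to a cyclopentene held on the same carbon: the carbonyl carbon bonds to the near alkene carbon and oxygen takes the far allylic hydrogen, giving A3; saturation of the ring C alkene then finishes the synthesis.
- For: the same concerted geometry that the chosen route uses at compound 7 sets the ring B carbinol and the cis fusion, so on that point it is equally strong, and it is highly convergent.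
- Against: the spiro carbon must be made stereogenic beforehand by two C-alkylations of the acyl trione, with no element other than the distant methyl/prenyl centre to tell its faces apart. The Lewis acid must act on a chelating enolised triketone. The prenyl alkene is a better ene donor than the cyclopentene, and the ring A carbonyls next to the spiro carbon are competing enophiles. The final hydrogenation must spare the prenyl group.
- Comparison: the chosen route runs the same pericyclic closure on a malonate that has one ketone and one alkene, and moves the spiro-centre problem to a ring closure where ring B dictates the face.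

Key step: step 12

Remark (assumption): the lithio-enamine alkylation of step 10 is taken to give the (S)-keto ester with tert-butyl L-valinate under the toluene/HMPA protocol; if the sense proves opposite, tert-butyl D-valinate is used with no other change.

Remark (assumption): (S)-linalool of high enantiomeric purity is taken as purchasable.

Remark (names): hydrindane positions are C1 (ring C carbinol carbon), C2, C3, C3a, C4 (ring B carbinol carbon), C5, C6 (carboxyl-bearing, later spiro carbon), C7, C7a; α is the face of the two ring-fusion hydrogens, β the opposite face; ring A is numbered as in the analysis.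

**Route**

Step 1
Reactants: 1 dimethyl malonate
Product: 2 dimethyl 2-methylidenepropanedioate
Conditions: (CH2O)n, Cu(OAc)2 (cat.), KOAc, AcOH, 100 °C; distil at reduced pressure, use at once
Reagents that add atoms: paraformaldehyde (as formaldehyde), C=O
Why: Knoevenagel-type methylenation of an active methylene compound; the product is freed from oligomers by distillation and used fresh because it polymerises readily.

Step 2
Reactants: 3 (S)-linalool
Product: 4 (S)-1-methylcyclopent-2-en-1-ol
Conditions: second-generation Grubbs catalyst RuCl2(=CHPh)(H2IMes)(PCy3) (0.2 mol%), neat, 25–40 °C; distil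
Reagents that add atoms: none
Why: Ring-closing metathesis to a five-membered ring, driven by loss of volatile isobutene; the carbinol stereocentre is not touched and becomes the ring C carbinol of the target.

Step 3
Reactants: 4 (S)-1-methylcyclopent-2-en-1-ol; 2 dimethyl 2-methylidenepropanedioate
Product: 6 dimethyl 2-{[(1R,5S)-5-hydroxy-5-methylcyclopent-2-en-1-yl]methyl}propanedioate, via aluminium alkoxide 5 (not isolated)
Conditions: Me2AlCl (1.1 equiv), CH2Cl2, −78 °C; then 2 (1.3 equiv), −78 → −30 °C; aq. Rochelle salt
Reagents that add atoms: none
Why: Lewis acid-promoted ene reaction of a doubly activated alkene; the alkoxide-bound aluminium of 5 chelates the diester and delivers its CH2 to the neighbouring alkene carbon on the oxygen-bearing face while the cis hydrogen of the far allylic CH2 is transferred, so the new centre is set cis to oxygen and the double bond moves one position. Bonding at the other alkene carbon has no allylic hydrogen to complete an ene reaction, and Me2AlCl scavenges protons that would dehydrate the allylic alcohol.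

Step 4
Reactants: 6 dimethyl 2-{[(1R,5S)-5-hydroxy-5-methylcyclopent-2-en-1-yl]methyl}propanedioate
Product: 7 dimethyl 2-{[(1R,5S)-5-hydroxy-5-methylcyclopent-2-en-1-yl]methyl}-2-(2-oxopropyl)propanedioate
Conditions: NaH (1.0 equiv), THF, 0 °C; chloroacetone, NaI (cat.), 0 → 25 °C
Reagents that add atoms: chloroacetone, CC(=O)CCl
Why: Malonate alkylation (SN2 at an α-halo ketone with iodide catalysis); one equivalent of base is consumed by the far more acidic malonate C–H, so the tertiary alcohol stays protonated and no stereocentre is affected.

Step 5
Reactants: 7 dimethyl 2-{[(1R,5S)-5-hydroxy-5-methylcyclopent-2-en-1-yl]methyl}-2-(2-oxopropyl)propanedioate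
Product: 9 dimethyl 1β,4β-dihydroxy-1α,4α-dimethyl-1,3a,4,5,7,7a-hexahydro-6H-indene-6,6-dicarboxylate (cis-fused; 3aα-H; 7aα-H), via aluminium alkoxide 8 (not isolated)
Conditions: Me2AlCl (2.5 equiv), CH2Cl2, −78 → 0 °C; aq. Rochelle salt
Reagents that add atoms: none
Why: Intramolecular carbonyl-ene reaction closing ring B; the three-atom tether forces bond formation on the cyclopentene face that carries it (cis fusion), and the carbonyl oxygen must lie over ring C to take the cis allylic hydrogen next to the ring C carbinol, which leaves the new hydroxyl cis to ring C and the methyl on the α face. The aluminium held by the ring C alkoxide in 8 sits where it can bind the ketone oxygen in that orientation.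

Step 6
Reactants: 9 dimethyl 1β,4β-dihydroxy-1α,4α-dimethyl-1,3a,4,5,7,7a-hexahydro-6H-indene-6,6-dicarboxylate
Product: 10 dimethyl 1β,4β-dihydroxy-1α,4α-dimethyloctahydro-6H-indene-6,6-dicarboxylate (cis-fused; 3aα-H; 7aα-H)
Conditions: H2 (1 atm), Rh/Al2O3 (5% Rh), EtOAc, 25 °C
Reagents that add atoms: none
Why: Heterogeneous catalytic hydrogenation of a cis-disubstituted ring alkene; no stereocentre is formed, and rhodium on alumina is chosen because it is less prone than palladium to cleave the allylic tertiary C–O bond.

Step 7
Reactants: 10 dimethyl 1β,4β-dihydroxy-1α,4α-dimethyloctahydro-6H-indene-6,6-dicarboxylate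
Product: 11 dimethyl 1α,4α-dimethyl-1β,4β-bis(triethylsilyloxy)octahydro-6H-indene-6,6-dicarboxylate
Conditions: Et3SiOTf (3 equiv), 2,6-lutidine, CH2Cl2, −40 → 25 °C
Reagents that add atoms: triethylsilyl trifluoromethanesulfonate, CC[Si](CC)(CC)OS(=O)(=O)C(F)(F)F
Why: Silylation of tertiary alcohols with a silyl triflate; protection at this point keeps either hydroxyl from lactonising onto an ester in step 8 and from interfering with the enolate chemistry of steps 11 and 12.

Step 8
Reactants: 11 dimethyl 1α,4α-dimethyl-1β,4β-bis(triethylsilyloxy)octahydro-6H-indene-6,6-dicarboxylate
Product: 12 methyl 1α,4α-dimethyl-1β,4β-bis(triethylsilyloxy)octahydro-1H-indene-6β-carboxylate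
Conditions: LiCl, H2O (2 equiv), DMSO, 150 °C
Reagents that add atoms: none
Why: Krapcho dealkoxycarbonylation (chloride demethylation, decarboxylation, protonation) under neutral conditions that silyl ethers tolerate; C6 is expected as a mixture of epimers (the equatorial 6β ester is drawn), which is of no consequence because this centre is planarised in step 12.

Step 9
Reactants: 13 methyl 2-methyl-3-oxobutanoate; 14 tert-butyl L-valinate
Product: 15 methyl (Z)-3-{[(2S)-1-tert-butoxy-3-methyl-1-oxobutan-2-yl]amino}-2-methylbut-2-enoate
Conditions: BF3·OEt2 (cat.), toluene, reflux, Dean–Stark trap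
Reagents that add atoms: none
Why: Enamine condensation of a β-keto ester with a primary amine; the hydrogen-bonded (Z)-enamino ester is the stable isomer.

Step 10
Reactants: 15 methyl (Z)-3-{[(2S)-1-tert-butoxy-3-methyl-1-oxobutan-2-yl]amino}-2-methylbut-2-enoate
Product: 17 methyl (2S)-2-acetyl-2,5-dimethylhex-4-enoate, via alkylated imine 16 (not isolated)
Conditions: LiN(i-Pr)2, toluene, −78 °C; HMPA (1 equiv); prenyl bromide, −78 → −55 °C; then 10% aq. citric acid, 25 °C
Reagents that add atoms: 1-bromo-3-methylbut-2-ene, CC(C)=CCBr; water, O
Why: Auxiliary-controlled alkylation of a chiral lithio-enamine: lithium is held by the nitrogen and both ester carbonyls in a rigid chelate whose isopropyl group screens one face, so the prenyl halide sets the quaternary centre; mild acid hydrolysis of imine 16 releases the ketone and returns the auxiliary. The new centre has no α-hydrogen and cannot racemise afterwards.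

Step 11
Reactants: 17 methyl (2S)-2-acetyl-2,5-dimethylhex-4-enoate; 12 methyl 1α,4α-dimethyl-1β,4β-bis(triethylsilyloxy)octahydro-1H-indene-6β-carboxylate
Product: 19 methyl (2S)-5-[1α,4α-dimethyl-1β,4β-bis(triethylsilyloxy)octahydro-1H-inden-6β-yl]-2-methyl-2-(3-methylbut-2-en-1-yl)-3,5-dioxopentanoate, via lithium enolate 18 (not isolated)
Conditions: 17 (2.4 equiv), LiN(i-Pr)2 (2.3 equiv), THF, −78 °C; then 12, −78 → 0 °C; aq. NH4Cl at 0 °C
Reagents that add atoms: none
Why: Crossed Claisen condensation of a ketone enolate with an ester; 17 can enolise only at its methyl group, the excess enolate deprotonates the β-diketone as it forms, and a cold quench keeps the diketone enolate from closing onto the pendant ester through oxygen.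

Step 12
Reactants: 19 methyl (2S)-5-[1α,4α-dimethyl-1β,4β-bis(triethylsilyloxy)octahydro-1H-inden-6β-yl]-2-methyl-2-(3-methylbut-2-en-1-yl)-3,5-dioxopentanoate
Product: 21 (4S)-3-hydroxy-4-methyl-4-(3-methylbut-2-en-1-yl)cyclohex-2-ene-1,5-dione spiro-linked at C6 to C6' of 1'α,4'α-dimethyl-1'β,4'β-bis(triethylsilyloxy)octahydroindene (C5=O on the β face of ring B), via dilithium dianion 20 (not isolated)
Conditions: LiN(i-Pr)2 (3.5 equiv), THF/DMPU (10:1), −78 → 0 °C; aq. NH4Cl at 0 °C
Reagents that add atoms: none
Why: Excess LiN(i-Pr)2 removes first a proton of the central CH2 and then the only other acidic C–H, the ring B methine, giving the extended dianion 20 whose terminal γ-carbon is its most nucleophilic site. That carbon attacks the methyl ester on the quaternary carbon, methoxide leaves, and the cyclic 1,3-dione is deprotonated at once between its carbonyls, which makes the closure irreversible. The closest known reaction type is the Claisen (Dieckmann-type) cyclisation of β-diketone dianions and of 3,5-dioxo esters to cyclohexane-1,3,5-triones, the laboratory counterpart of triketide cyclisation. Ring A closes in the 6-(enolendo)-exo-trig mode. The new spiro stereocentre is controlled by ring B: in its preferred chair the C4' methyl is axial and 1,3 to the enolate carbon, so the ester carbon is taken up on the equatorial face, cis to the C4' silyloxy group. The former stereocentre at C6' is erased in 20, so both epimers of 19 converge. The step needs C- rather than O-acylation (the enolate oxygen could close to a pyran-2,4-dione); complete dianion formation at −78 °C before warming secures this, and lithium methoxide can reopen any enol lactone. The methyl/prenyl centre has no α-hydrogen and survives unchanged.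

Step 13
Reactants: 21 spiro enol-dione (as named in step 12); 22 (R)-2-methylbutanoic acid
Product: 24 bis(triethylsilyl) ether of the target (2-[(2R)-2-methylbutanoyl] derivative of 21), via enol ester 23 (not isolated)
Conditions: 22 (1.2 equiv), DCC (1.3 equiv), DMAP (1.3 equiv), CH2Cl2, 0 → 25 °C
Reagents that add atoms: none
Why: Carbodiimide-mediated O-acylation of the cyclic 1,3-dione followed by DMAP-mediated O-to-C acyl migration (Fries-type shift through the acylpyridinium/dione enolate pair); either enol oxygen leads to the same C2-acyl product, and the third carbonyl cannot enolise. The side-chain centre comes from 22 and is exposed only to a weak base at room temperature.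

Step 14
Reactants: 24 bis(triethylsilyl) ether of the target
Product: 25 CNP0236509.3 (target)
Conditions: HF·pyridine, THF/pyridine, 0 → 25 °C
Reagents that add atoms: none
Why: Fluoride-mediated desilylation of the two tertiary silyl ethers under buffered, weakly acidic conditions that do not dehydrate the carbinols, cyclise the prenyl group or epimerise the acyl chain.

**Compound list**

1 | dimethyl malonate | COC(=O)CC(=O)OC | starting material
2 | dimethyl 2-methylidenepropanedioate | COC(=O)C(=C)C(=O)OC | intermediate
3 | (S)-linalool, (3S)-3,7-dimethylocta-1,6-dien-3-ol | C=C[C@@](C)(O)CCC=C(C)C | starting material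
4 | (S)-1-methylcyclopent-2-en-1-ol | C[C@@]1(O)C=CCC1 | intermediate
5 | chloro(methyl)aluminium (S)-1-methylcyclopent-2-en-1-olate (not isolated) | C[Al](Cl)O[C@]1(C)C=CCC1 | intermediate
6 | dimethyl 2-{[(1R,5S)-5-hydroxy-5-methylcyclopent-2-en-1-yl]methyl}propanedioate (CH2 cis to OH) | COC(=O)C(C[C@@H]1C=CC[C@]1(C)O)C(=O)OC | intermediate
7 | dimethyl 2-{[(1R,5S)-5-hydroxy-5-methylcyclopent-2-en-1-yl]methyl}-2-(2-oxopropyl)propanedioate | COC(=O)C(CC(C)=O)(C[C@@H]1C=CC[C@]1(C)O)C(=O)OC | intermediate
8 | chloro(methyl)aluminium alkoxide of 7 (not isolated) | COC(=O)C(CC(C)=O)(C[C@@H]1C=CC[C@]1(C)O[Al](C)Cl)C(=O)OC | intermediate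
9 | dimethyl 1β,4β-dihydroxy-1α,4α-dimethyl-1,3a,4,5,7,7a-hexahydro-6H-indene-6,6-dicarboxylate (cis-fused; 3aα-H; 7aα-H; C2=C3 alkene) | COC(=O)C1(C(=O)OC)C[C@@H]2[C@@H](C=C[C@]2(C)O)[C@@](C)(O)C1 | intermediate
10 | dimethyl 1β,4β-dihydroxy-1α,4α-dimethyloctahydro-6H-indene-6,6-dicarboxylate (cis-fused; 3aα-H; 7aα-H) | COC(=O)C1(C(=O)OC)C[C@@H]2[C@@H](CC[C@]2(C)O)[C@@](C)(O)C1 | intermediate
11 | dimethyl 1α,4α-dimethyl-1β,4β-bis(triethylsilyloxy)octahydro-6H-indene-6,6-dicarboxylate | COC(=O)C1(C(=O)OC)C[C@@H]2[C@@H](CC[C@]2(C)O[Si](CC)(CC)CC)[C@@](C)(O[Si](CC)(CC)CC)C1 | intermediate
12 | methyl 1α,4α-dimethyl-1β,4β-bis(triethylsilyloxy)octahydro-1H-indene-6β-carboxylate | COC(=O)[C@H]1C[C@@H]2[C@@H](CC[C@]2(C)O[Si](CC)(CC)CC)[C@@](C)(O[Si](CC)(CC)CC)C1 | intermediate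
13 | methyl 2-methyl-3-oxobutanoate | COC(=O)C(C)C(C)=O | starting material
14 | tert-butyl L-valinate | CC(C)[C@H](N)C(=O)OC(C)(C)C | starting material
15 | methyl (Z)-3-{[(2S)-1-tert-butoxy-3-methyl-1-oxobutan-2-yl]amino}-2-methylbut-2-enoate | COC(=O)/C(C)=C(C)\N[C@@H](C(C)C)C(=O)OC(C)(C)C | intermediate
16 | methyl (2S)-3-{[(2S)-1-tert-butoxy-3-methyl-1-oxobutan-2-yl]imino}-2-methyl-2-(3-methylbut-2-en-1-yl)butanoate (not isolated) | COC(=O)[C@@](C)(CC=C(C)C)C(C)=N[C@@H](C(C)C)C(=O)OC(C)(C)C | intermediate
17 | methyl (2S)-2-acetyl-2,5-dimethylhex-4-enoate | COC(=O)[C@@](C)(CC=C(C)C)C(C)=O | intermediate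
18 | lithium enolate of 17 (methyl side; not isolated) | COC(=O)[C@@](C)(CC=C(C)C)C(=C)O[Li] | intermediate
19 | methyl (2S)-5-[1α,4α-dimethyl-1β,4β-bis(triethylsilyloxy)octahydro-1H-inden-6β-yl]-2-methyl-2-(3-methylbut-2-en-1-yl)-3,5-dioxopentanoate | COC(=O)[C@@](C)(CC=C(C)C)C(=O)CC(=O)[C@H]1C[C@@H]2[C@@H](CC[C@]2(C)O[Si](CC)(CC)CC)[C@@](C)(O[Si](CC)(CC)CC)C1 | intermediate
20 | dilithium dianion of 19 (exocyclic enolate at C6'; not isolated) | COC(=O)[C@@](C)(CC=C(C)C)C(O[Li])=CC(O[Li])=C1C[C@@H]2[C@@H](CC[C@]2(C)O[Si](CC)(CC)CC)[C@@](C)(O[Si](CC)(CC)CC)C1 | intermediate
21 | (4S)-3-hydroxy-4-methyl-4-(3-methylbut-2-en-1-yl)cyclohex-2-ene-1,5-dione spiro-linked at C6 to C6' of 1'α,4'α-dimethyl-1'β,4'β-bis(triethylsilyloxy)octahydroindene (C5=O β, C1=O α on ring B) | C1=C(O)[C@](C)(CC=C(C)C)C(=O)[C@]2(C[C@@H]3[C@@H](CC[C@]3(C)O[Si](CC)(CC)CC)[C@@](C)(O[Si](CC)(CC)CC)C2)C1=O | intermediate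
22 | (R)-2-methylbutanoic acid | CC[C@@H](C)C(O)=O | starting material
23 | enol (2R)-2-methylbutanoate of 21 at the C3 oxygen (or its C1-oxygen regioisomer; not isolated) | C1=C(OC(=O)[C@H](C)CC)[C@](C)(CC=C(C)C)C(=O)[C@]2(C[C@@H]3[C@@H](CC[C@]3(C)O[Si](CC)(CC)CC)[C@@](C)(O[Si](CC)(CC)CC)C2)C1=O | intermediate
24 | bis(triethylsilyl) ether of the target | CC[C@@H](C)C(=O)C1=C(O)[C@](C)(CC=C(C)C)C(=O)[C@]2(C[C@@H]3[C@@H](CC[C@]3(C)O[Si](CC)(CC)CC)[C@@](C)(O[Si](CC)(CC)CC)C2)C1=O | intermediate
25 | CNP0236509.3 | CC[C@@H](C)C(=O)C1=C(O)[C@](C)(CC=C(C)C)C(=O)[C@]2(C[C@@H]3[C@@H](CC[C@]3(C)O)[C@@](C)(O)C2)C1=O | target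

**Step count and risks**

Total: 14 steps. Longest linear sequence: 11 steps (steps 2–8 and 11–14, from 3). Steps 1, 9 and 10 prepare the two side fragments.

Least certain steps:

Step 12 (key step). Most likely to go wrong: acylation through oxygen, in which the diketone enolate closes onto the ester to an enol lactone before the hindered methine is deprotonated; incomplete γ-deprotonation; or attack on the axial face of ring B. Fallback, from 19 back to 21: the diketone of 19 is masked as its sodium enolate (NaH) and the ester is reduced with i-Bu2AlH at −78 °C to the aldehyde F1 (19 with CHO in place of CO2Me). LiN(i-Pr)2 (2.2 equiv) at −78 °C forms the same dianion, whose γ-carbon now adds to the aldehyde in an intramolecular aldol reaction that cannot O-acylate, giving the hydroxy dione F2 (21 with CH–OH at C5) under the same facial control. Dess–Martin periodinane then oxidises C5 to the ketone, which is 21.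

Step 3. Most likely to go wrong: ionisation or semipinacol-type rearrangement of the tertiary allylic alkoxide under the Lewis acid, bonding of the enophile to the less hindered alkene carbon, conjugate addition through oxygen, or polymerisation of 2. Fallback, from 4 back to 6, using a silicon tether and radical chemistry instead of an ene reaction:
- 4 is silylated with (bromomethyl)chlorodimethylsilane and imidazole to the bromomethylsilyl ether F3 and converted with NaI in acetone into the iodomethylsilyl ether F4.
- Et3B/air-initiated iodine-atom-transfer cyclisation (5-exo, necessarily cis to oxygen) gives the bicyclic iodide F5 with iodine trans to the new CH2.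
- DBU removes HI, which for stereoelectronic reasons is possible only toward the ring CH2, giving the bicyclic alkene F6.
- Tamao oxidation (KF, KHCO3, H2O2) gives the cis diol F7.
- I2/PPh3/imidazole converts its primary hydroxyl into the iodide F8, which the sodium salt of 1 displaces to give 6.

Step 5. Most likely to go wrong: the unactivated methyl ketone is too weak an enophile for a 1,2-disubstituted alkene, so that nothing happens, methyl is transferred from aluminium to the ketone, or the allylic tertiary alkoxide of the product ionises. Fallback, from 6 back to 10, using an activated enophile and later deoxygenation: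
- 6 is alkylated (NaH) with methyl bromopyruvate to the α-keto ester F9.
- Its activated ketone undergoes the same intramolecular ene reaction on heating or with SnCl4 to give the hydroxy triester F10, with the identical transition-state geometry (oxygen over ring C, an ester where the methyl will be).
- NaBH4 in methanol reduces only the α-hydroxy ester, to the primary alcohol F11.
- I2/PPh3/imidazole gives the iodide F12.
- H2 over Pd/C with Et3N removes iodine and saturates the ring C alkene, giving 10.

Step 10. Most likely to go wrong: poor or reversed facial selectivity in the alkylation of the acyclic lithio-enamine (loss of chelate geometry, N-alkylation), which would erode enantiomeric purity at the centre that cannot be corrected later. Fallback, from 13 back to 17: 13 is alkylated with NaH and prenyl bromide to the racemic keto ester F13, which is resolved by preparative chromatography on a chiral stationary phase.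

Step 11. Most likely to go wrong: slow acyl transfer to the hindered secondary ester, so that proton transfer and enolate self-condensation take over, or premature ring closure of the product enolate through oxygen on warming. Fallback, from 12 back to 19: 12 is saponified (LiOH, THF/MeOH/H2O) to the acid F14 and activated with 1,1'-carbonyldiimidazole to the acyl imidazole F15, which acylates enolate 18 at −78 °C.

Step 13. Most likely to go wrong: epimerisation at the α-carbon of the acyl group through the acylpyridinium or a ketene, or stalling at the enol ester. Fallback, from 21 and 22 back to 24: 22 is converted (1H-benzotriazole, SOCl2) into the N-acylbenzotriazole F16, which C-acylates 21 directly under soft enolisation (MgBr2·OEt2, i-Pr2NEt, CH2Cl2) through the chelated magnesium enolate.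

**Further compounds**

F1 | step 12 | aldehyde analogue of 19 (formyl in place of the methyl ester; same configuration) | O=C[C@@](C)(CC=C(C)C)C(=O)CC(=O)[C@H]1C[C@@H]2[C@@H](CC[C@]2(C)O[Si](CC)(CC)CC)[C@@](C)(O[Si](CC)(CC)CC)C1
F2 | step 12 | hydroxy dione (21 with CH–OH at C5 of ring A; carbinol configuration immaterial) | C1=C(O)[C@](C)(CC=C(C)C)C(O)[C@]2(C[C@@H]3[C@@H](CC[C@]3(C)O[Si](CC)(CC)CC)[C@@](C)(O[Si](CC)(CC)CC)C2)C1=O
F3 | step 3 | (S)-(bromomethyl)dimethyl[(1-methylcyclopent-2-en-1-yl)oxy]silane | BrC[Si](C)(C)O[C@]1(C)C=CCC1
F4 | step 3 | (S)-(iodomethyl)dimethyl[(1-methylcyclopent-2-en-1-yl)oxy]silane | IC[Si](C)(C)O[C@]1(C)C=CCC1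
F5 | step 3 | cis-fused bicyclic oxasilolane iodide (iodine trans to the CH2Si bridge) | C[Si]1(C)C[C@@H]2[C@@H](I)CC[C@]2(C)O1
F6 | step 3 | cis-fused bicyclic oxasilolane with ring alkene | C[Si]1(C)C[C@@H]2C=CC[C@]2(C)O1
F7 | step 3 | cis-2-(hydroxymethyl)-1-methylcyclopent-3-en-1-ol (carbinol centre as in 4) | OC[C@@H]1C=CC[C@]1(C)O
F8 | step 3 | cis-2-(iodomethyl)-1-methylcyclopent-3-en-1-ol | IC[C@@H]1C=CC[C@]1(C)O
F9 | step 5 | dimethyl 2-{[(1R,5S)-5-hydroxy-5-methylcyclopent-2-en-1-yl]methyl}-2-(3-methoxy-2,3-dioxopropyl)propanedioate | COC(=O)C(=O)CC(C[C@@H]1C=CC[C@]1(C)O)(C(=O)OC)C(=O)OC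
F10 | step 5 | trimethyl ester analogue of 9 (CO2Me in place of the C4 methyl) | COC(=O)C1(C(=O)OC)C[C@@H]2[C@@H](C=C[C@]2(C)O)[C@@](C(=O)OC)(O)C1
F11 | step 5 | hydroxymethyl analogue of 9 (CH2OH in place of the C4 methyl) | COC(=O)C1(C(=O)OC)C[C@@H]2[C@@H](C=C[C@]2(C)O)[C@@](CO)(O)C1
F12 | step 5 | iodomethyl analogue of 9 (CH2I in place of the C4 methyl) | COC(=O)C1(C(=O)OC)C[C@@H]2[C@@H](C=C[C@]2(C)O)[C@@](CI)(O)C1
F13 | step 10 | racemic methyl 2-acetyl-2,5-dimethylhex-4-enoate | COC(=O)C(C)(CC=C(C)C)C(C)=O
F14 | step 11 | 1α,4α-dimethyl-1β,4β-bis(triethylsilyloxy)octahydro-1H-indene-6β-carboxylic acid | OC(=O)[C@H]1C[C@@H]2[C@@H](CC[C@]2(C)O[Si](CC)(CC)CC)[C@@](C)(O[Si](CC)(CC)CC)C1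
F15 | step 11 | acyl imidazole of F14 | O=C(n1ccnc1)[C@H]1C[C@@H]2[C@@H](CC[C@]2(C)O[Si](CC)(CC)CC)[C@@](C)(O[Si](CC)(CC)CC)C1
F16 | step 13 | (2R)-1-(benzotriazol-1-yl)-2-methylbutan-1-one | CC[C@@H](C)C(=O)n1nnc2ccccc21
A1 | alternative 1 | dimethyl 1β-hydroxy-1α-methyl-4-methylideneoctahydro-6H-indene-6,6-dicarboxylate (cis-fused) | COC(=O)C1(C(=O)OC)C[C@@H]2[C@@H](CC[C@]2(C)O)C(=C)C1
A2 | alternative 2 | acyl trione carrying at C6 a CH2 link to a 2-oxocyclopentyl ring that bears a 2-methyloxiran-2-yl group | CC[C@@H](C)C(=O)C1=C(O)C(C[C@@H]2[C@@H](CCC2=O)[C@]3(C)CO3)=C(O)[C@@](C)(CC=C(C)C)C1=O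
A3 | alternative 3 | dehydro target with a double bond in ring C next to the ring C carbinol | CC[C@@H](C)C(=O)C1=C(O)[C@](C)(CC=C(C)C)C(=O)[C@]2(C[C@@H]3[C@@H](C=C[C@]3(C)O)[C@@](C)(O)C2)C1=O
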